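The target in the dawn flask stood at 85.8 % after 80.0 min, and I wanted its share at 4.0 h; the midnight run had been charged the same, but with half the protic impurity.

the same everywhere: starting material 0.20 M
- dawn: reagent 0.20 M; protic impurity 0.040 M; the very flask that is asked about, followed so far
- midnight: reagent 0.20 M; protic impurity 0.020 M; run made earlier
- flask: reagent 0.200 M; protic impurity 0.0400 M; time 4.0 h

dawn run (percent of the starting material charged)

| time / min | intermediate / % | side product / % | starting material / % | target / % |
|---|---|---|---|---|
| 10.0 | 0 | 0 | 36.8 | 62.5 |
| 25.0 | 0.1 | 0.7 | 22.0 | 75.0 |
| 50.0 | 0.9 | 1.2 | 12.9 | 83.2 |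
| 80.0 | 0.4 | 1.6 | 7.4 | 85.8 |

midnight run (percent of the starting material charged)

| time / h | intermediate / % | side product / % | starting material / % | target / % |
|---|---|---|---|---|
| 0.500 | 0 | 0.6 | 19.7 | 76.7 |
| 1.33 | 0 | 0.9 | 10.0 | 87.2 |
| 2.50 | 0.5 | 1.8 | 4.3 | 89.3 |
| 4.00 | 0 | 2.0 | 1.8 | 91.6 |

(each reading ± 0.5 percentage points)

* the largest share of what was charged as starting material, at 4.0 h belongs to (starting material / side product / target / intermediate)
* the largest share itself, whichever of these holds it, in percent of the starting material charged

- percentages count the starting material that a species holds: one side product counts as two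
- steps thought possible: starting material + target -> side product; starting material <-> intermediate + leaving ligand; reagent + intermediate -> target; starting material + protic impurity -> quenched substrate

I reckoned this by counting half-lives. In the midnight run the starting material fell from 4.3 % at 2.50 h to 1.8 % at 4.00 h, so the tail half-life h, the time in which the starting material still present halves late in a run, treated as a pseudo-first-order half-life, came to 1.19 h. The two readings behind h carry 0.5 percentage points each, so h was a rough figure. The last dawn pair, read earlier in its run, gave a shorter 0.624 h, but the midnight pair before the last also gave a shorter 0.961 h, so I took h for the late hours of the dawn flask.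

The dawn flask had 2.67 h to go, which is 2.23 half-lives, so I reckoned its starting material down from the reading of 7.4 % to 1.57 %. Of the starting material consumed by 80.0 min, the readings put 92.7 % in the target, and holding that share gave me 91.2 % of target.

The forecast named target at 90.5 %: “Target therefore ends near 90%, slightly below the midnight run.” My figure stood 0.7 points above it.

The simulated dawn flask gave target at 90.4 %.

    starting material + target → side product (k = 0.180 L mol⁻¹ h⁻¹)
    starting material ⇌ intermediate + leaving ligand, settled at all times (K = 9.10 × 10⁻⁴ M)
    reagent + intermediate → target (k = 4700 L mol⁻¹ h⁻¹)
    starting material + protic impurity → quenched substrate (k = 5.40 L mol⁻¹ h⁻¹)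

From 2.00 h to 4.00 h its starting material fell from 4.61 % to 1.30 %, which is 1.83 halvings against 1.68 counted with h. The quenching of starting material by protic impurity had 65 % of its turnover up to 4.0 h behind it at 0.800 h, and that turnover came to 6.45 % of the starting material charged. In the neighbour charged with 0.50 M of reagent, 4.0 h was 3.36 of h, worth 9.73 % of the charge left, yet it held less, 0 %, with 61 % of its reagent remaining against 8.7 % in the dawn flask.

Readings and results were computed from invented constants; scatter was added.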